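**Retrosynthetic overview**

1. The target is a 2-methyl-2,3-epoxycyclohexanone (C1 ketone, C2–C3 oxirane, acetates on C4 and C6, dienyl side chain on C5). The two acetates are carried as silyl ethers, so the working goal is bis-silyl ether 26.
2. Key disconnection: the C1–C2 bond between the ketone carbon and the methyl-bearing oxirane carbon, cut together with the oxirane C3–O bond. This leads to acyclic keto aldehyde 23 (C1 aldehyde, C2 methyl ketone, chloride on C3).
3. Enabling feature: C1 and C2 are adjacent, both oxygen-bearing and both carbonyl-derived (like polarity), and the C2 oxygen is bridged to C3. A carbene reverses the polarity of the C1 aldehyde (crossed benzoin) and joins C1 to C2; the new C2 alkoxide then displaces the C3 chloride. The carbocycle forms first and the oxirane second, in one flask.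
4. Precursor 23 is built linearly: C5–C6 by an Evans syn-aldol of a senecioyl imide dienolate; the side chain from the resulting isopropenyl group (allylic oxidation, catalytic asymmetric allylboration, cross-metathesis, angeloylation); C3–C4 by a proline-catalysed anti-aldol of chloroacetone.
5. Stereocontrol: auxiliary sets C5 and C6; (R)-proline sets C3 and C4; the phosphoric acid sets C2'; in the key step C3 is inverted and C2 is relayed from C3. No ring exists before the key step.

Key step: step 15

Remark: the side-chain ester is taken as the angelate, (Z)-2-methylbut-2-enoate, as the SMILES shows. Locants used throughout are those of the target: C1 ketone, C2 methyl-bearing oxirane carbon, C3 oxirane CH, C4 acetoxy carbon next to C3, C5 side-chain carbon, C6 acetoxy carbon next to C1; side chain C1'(=CH2)–C2'H(O-angeloyl)–C3'H2–C4'H=C5'(CH3)2. Acyclic intermediates keep these locants, and CIP descriptors are given with them. TBS = tert-butyldimethylsilyl. "Side chain" in a name means the full angeloylated chain.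

**Step 1**
Reactants: 1 (S)-4-benzyloxazolidin-2-one; 2 3-methylbut-2-enoyl chloride
Product: 3 (S)-4-benzyl-3-(3-methylbut-2-enoyl)oxazolidin-2-one
Conditions: n-BuLi, THF, −78 °C; then 2, −78 → 0 °C
Reagents that add atoms: none
Why: N-acylation of the lithiated oxazolidinone by an acid chloride is the standard entry to Evans imides and brings in the purchased stereocentre that will control C5 and C6.

**Step 2**
Reactants: 3 (S)-4-benzyl-3-(3-methylbut-2-enoyl)oxazolidin-2-one; 4 (tert-butyldimethylsilyloxy)acetaldehyde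
Product: 6 syn-aldol imide (5S,6S) with acyl chain C4(=O)–C5H(isopropenyl)–C6H(OH)–C1H2OTBS, via Z-dibutylboron dienolate 5 (not isolated)
Conditions: Bu2BOTf, Et3N, CH2Cl2, −78 → 0 °C; then 4, −78 °C; pH 7 buffer, MeOH, H2O2, 0 °C
Reagents that add atoms: none
Why: Evans syn-aldol of a crotonate-type imide, in which soft enolisation removes a γ-proton and the Z boron dienolate reacts at its α-carbon through a Zimmerman–Traxler chair on the face away from the benzyl group, which should set C5 and C6 syn as (5S,6S) and leave the isopropenyl group deconjugated.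

**Step 3**
Reactants: 6 syn-aldol imide
Product: 7 C6 TBS ether of 6 (5S,6S)
Conditions: TBSOTf, 2,6-lutidine, CH2Cl2, −78 → 0 °C
Reagents that add atoms: tert-butyldimethylsilyl trifluoromethanesulfonate, CC(C)(C)[Si](C)(C)OS(=O)(=O)C(F)(F)F
Why: Silylation of a β-hydroxy imide with a silyl triflate and a hindered pyridine base is reliable and protects C6–OH as the same ether as C1–OH.

**Step 4**
Reactants: 7 bis-TBS imide
Product: 8 allylic alcohol (5S,6S) in which the C5 substituent is C1'(=CH2)–C2'H2OH
Conditions: SeO2 (0.5 equiv), t-BuOOH, CH2Cl2, 0 → 23 °C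
Reagents that add atoms: tert-butyl hydroperoxide, CC(C)(C)OO
Why: Riley allylic oxidation (ene reaction, then [2,3]-sigmatropic shift) of the 1,1-disubstituted alkene should hydroxylate the methyl group, because the only other allylic C–H (C5–H) is a hindered methine next to the imide carbonyl.

**Step 5**
Reactants: 8 allylic alcohol
Product: 9 enal (5S,6S) in which the C5 substituent is C1'(=CH2)–C2'HO
Conditions: Dess–Martin periodinane, pyridine, CH2Cl2, 0 °C
Reagents that add atoms: none
Why: Dess–Martin oxidation gives the α-substituted acrolein under buffered, non-basic conditions that should not move the double bond into conjugation with the imide.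

**Step 6**
Reactants: 9 enal; 10 allylboronic acid pinacol ester
Product: 12 homoallylic alcohol (5S,6S,2'S) with C5 substituent C1'(=CH2)–C2'H(OH)–CH2–CH=CH2, via pinacol borate ester 11 (not isolated)
Conditions: (S)-3,3'-bis(2,4,6-triisopropylphenyl)-1,1'-binaphthyl-2,2'-diyl hydrogen phosphate [(S)-TRIP] (5 mol%), toluene, −30 °C; aqueous work-up
Reagents that add atoms: none
Why: Chiral phosphoric acid-catalysed allylboration of an α,β-unsaturated aldehyde runs through a closed six-membered transition state in which the catalyst, not the remote C5 centre, selects the aldehyde face, and the (S)-acid should deliver allyl to the Si face and set C2' as (S).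

**Step 7**
Reactants: 12 homoallylic alcohol; 13 2-methylbut-2-ene
Product: 14 prenyl carbinol (5S,6S,2'S) with C5 substituent C1'(=CH2)–C2'H(OH)–CH2–CH=C(CH3)2
Conditions: second-generation Grubbs catalyst RuCl2(=CHPh)(H2IMes)(PCy3) (5 mol%), 13 (excess), CH2Cl2, 40 °C
Reagents that add atoms: none
Why: Cross-metathesis of the monosubstituted alkene with excess 2-methylbut-2-ene installs the trisubstituted terminus, while the hindered 1,1-disubstituted C1' methylene should not engage the ruthenium carbene.

**Step 8**
Reactants: 14 prenyl carbinol; 15 angelic acid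
Product: 16 angelate imide (5S,6S,2'S) carrying the complete side chain
Conditions: 15, 2,4,6-trichlorobenzoyl chloride, Et3N, toluene, 23 °C; then 14, 80 °C
Reagents that add atoms: none
Why: Yamaguchi-type esterification through the mixed anhydride formed in the flask acylates the hindered allylic alcohol without 4-(dimethylamino)pyridine, which should preserve the Z geometry of the angelate.

**Step 9**
Reactants: 16 angelate imide
Product: 17 primary alcohol (5R,6S,2'S) HOC4H2–C5H(side chain)–C6H(OTBS)–C1H2OTBS
Conditions: LiBH4, MeOH (1.1 equiv), Et2O, 0 °C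
Reagents that add atoms: none
Why: Reductive cleavage of an Evans imide with lithium borohydride is standard and should be much faster than reduction of the hindered conjugated ester.

**Step 10**
Reactants: 17 primary alcohol
Product: 18 aldehyde (5S,6S,2'S) OHC4–C5H(side chain)–C6H(OTBS)–C1H2OTBS
Conditions: Dess–Martin periodinane, pyridine, CH2Cl2, 0 °C; used at once
Reagents that add atoms: none
Why: Dess–Martin oxidation gives the α-branched β,γ-unsaturated aldehyde without a base strong enough to epimerise C5 or conjugate the C1' methylene.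

**Step 11**
Reactants: 18 aldehyde; 19 chloroacetone
Product: 20 anti-chlorohydrin (3R,4R,5R,6S,2'S) CH3–C2(=O)–C3HCl–C4H(OH)–C5H(side chain)–C6H(OTBS)–C1H2OTBS
Conditions: (R)-proline (30 mol%), 19 (10 equiv), DMSO, 4 °C
Reagents that add atoms: none
Why: Proline-catalysed direct aldol of chloroacetone, in which the enamine at the chlorinated carbon adds through the acid-organised chair transition state to give the anti-chlorohydrin, and (R)-proline should set (3R,4R), which is also the Felkin–Anh sense if the silyloxy-bearing C6 branch acts as the large group.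

**Step 12**
Reactants: 20 anti-chlorohydrin
Product: 21 C4 TBS ether of 20 (3R,4R,5S,6S,2'S)
Conditions: TBSOTf, 2,6-lutidine, CH2Cl2, −78 °C
Reagents that add atoms: tert-butyldimethylsilyl trifluoromethanesulfonate, CC(C)(C)[Si](C)(C)OS(=O)(=O)C(F)(F)F
Why: Low-temperature silylation with the triflate and a weak hindered base should cap C4–OH before the chlorohydrin can close to an oxirane or eliminate.

**Step 13**
Reactants: 21 tris-TBS chloro ketone
Product: 22 C1 primary alcohol (3R,4R,5S,6S,2'S)
Conditions: HF·pyridine, pyridine, THF, 0 °C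
Reagents that add atoms: none
Why: Buffered hydrogen fluoride–pyridine cleaves a primary silyl ether much faster than hindered secondary ones, a standard selective desilylation.

**Step 14**
Reactants: 22 primary alcohol
Product: 23 keto aldehyde (3R,4R,5S,6S,2'S) OHC1–C6H(OTBS)–C5H(side chain)–C4H(OTBS)–C3HCl–C2(=O)–CH3
Conditions: Dess–Martin periodinane, pyridine, CH2Cl2, 0 °C; used at once
Reagents that add atoms: none
Why: Dess–Martin oxidation gives the α-silyloxy aldehyde under neutral conditions that should leave the α-chloro ketone and its C3 configuration untouched.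

**Step 15**
Reactants: 23 keto aldehyde
Product: 26 bis-TBS epoxy ketone (2S,3S,4R,5R,6S,2'S), via Breslow intermediate 24 (not isolated), via chlorohydrin ketol 25 (not isolated)
Conditions: 2-(pentafluorophenyl)-6,7-dihydro-5H-pyrrolo[2,1-c][1,2,4]triazol-2-ium tetrafluoroborate (20 mol%), i-Pr2NEt (20 mol%), CH2Cl2, 23 °C; then 1,8-diazabicyclo[5.4.0]undec-7-ene (DBU, 1.2 equiv), 0 °C
Reagents that add atoms: none
Why: Proposed new method: the triazolylidene adds to the C1 aldehyde to give Breslow intermediate 24, whose nucleophilic C1 attacks the C2 ketone (6-exo-trig crossed benzoin) to give ketol 25 after release of the carbene, and on addition of DBU the C2 alkoxide displaces the axial C3 chloride from the rear (3-exo-tet), so cyclohexanone and oxirane arise in one flask. The closest known reaction types are the carbene-catalysed intramolecular aldehyde–ketone benzoin of polyoxygenated keto aldehydes and the addition of stoichiometric acyl anion equivalents to α-halo ketones to give epoxides; their catalytic union on an α-chloro ketone acceptor is not established. C2 is set in a chair transition state with the C4 and C6 silyloxy groups and the C5 side chain equatorial, the C3 chloride axial and the ketone oxygen opposed to the C–Cl dipole, which puts the new C2–O bond anti to C3–Cl and the methyl group equatorial, and C3 is then inverted stereospecifically in the SN2 closure. A benzoin adduct with oxygen cis to chlorine cannot close and should return to 23 by the reversible retro-benzoin, so the C3–C4 relationship from step 11 is relayed to both oxirane carbons. The step needs carbonyl addition at C2 to outrun SN2 acylation at C3 by the Breslow intermediate (5-exo-tet) and Darzens-type attack of the chloro ketone enolate on the aldehyde; this is secured by the fast, reversible carbonyl addition at room temperature with only a catalytic weak base, and by adding DBU only after the aldehyde is consumed.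

**Step 16**
Reactants: 26 bis-TBS epoxy ketone
Product: 27 diol (2S,3S,4R,5R,6S,2'S)
Conditions: HF·pyridine, pyridine, THF, 0 → 23 °C
Reagents that add atoms: none
Why: Buffered fluoride cleavage of the two secondary silyl ethers avoids the basic conditions that could open the oxirane or epimerise C6.

**Step 17**
Reactants: 27 diol; 28 acetic anhydride
Product: 29 target (2S,3S,4R,5R,6S,2'S)
Conditions: 28, pyridine, 4-(dimethylamino)pyridine (cat.), CH2Cl2, 0 °C
Reagents that add atoms: none
Why: Acetylation of the two secondary alcohols under mild amine catalysis should complete the target without touching the oxirane, the ketone or the angelate.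

**Compound list**

1 | (S)-4-benzyloxazolidin-2-one | O=C1N[C@@H](Cc2ccccc2)CO1 | starting material
2 | 3-methylbut-2-enoyl chloride | CC(C)=CC(Cl)=O | starting material
3 | (S)-4-benzyl-3-(3-methylbut-2-enoyl)oxazolidin-2-one | CC(C)=CC(=O)N1[C@@H](Cc2ccccc2)COC1=O | intermediate
4 | (tert-butyldimethylsilyloxy)acetaldehyde | O=CCO[Si](C)(C)C(C)(C)C | starting material
5 | Z-dibutylboron dienolate of 3 (not isolated) | C=C(C)/C=C(\OB(CCCC)CCCC)N1[C@@H](Cc2ccccc2)COC1=O | intermediate
6 | syn-aldol imide (5S,6S): C4(=O)–C5H(isopropenyl)–C6H(OH)–C1H2OTBS on the (S)-auxiliary | C=C(C)[C@@H]([C@H](O)CO[Si](C)(C)C(C)(C)C)C(=O)N1[C@@H](Cc2ccccc2)COC1=O | intermediate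
7 | C6 TBS ether of 6 (5S,6S) | C=C(C)[C@@H]([C@H](O[Si](C)(C)C(C)(C)C)CO[Si](C)(C)C(C)(C)C)C(=O)N1[C@@H](Cc2ccccc2)COC1=O | intermediate
8 | allylic alcohol (5S,6S), C5 substituent C1'(=CH2)–C2'H2OH | C=C(CO)[C@@H]([C@H](O[Si](C)(C)C(C)(C)C)CO[Si](C)(C)C(C)(C)C)C(=O)N1[C@@H](Cc2ccccc2)COC1=O | intermediate
9 | enal (5S,6S), C5 substituent C1'(=CH2)–C2'HO | C=C(C=O)[C@@H]([C@H](O[Si](C)(C)C(C)(C)C)CO[Si](C)(C)C(C)(C)C)C(=O)N1[C@@H](Cc2ccccc2)COC1=O | intermediate
10 | allylboronic acid pinacol ester | C=CCB1OC(C)(C)C(C)(C)O1 | starting material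
11 | pinacol borate ester of 12 (not isolated) | C=C([C@@H]([C@H](O[Si](C)(C)C(C)(C)C)CO[Si](C)(C)C(C)(C)C)C(=O)N1[C@@H](Cc2ccccc2)COC1=O)[C@H](CC=C)OB1OC(C)(C)C(C)(C)O1 | intermediate
12 | homoallylic alcohol (5S,6S,2'S) | C=C([C@@H]([C@H](O[Si](C)(C)C(C)(C)C)CO[Si](C)(C)C(C)(C)C)C(=O)N1[C@@H](Cc2ccccc2)COC1=O)[C@H](CC=C)O | intermediate
13 | 2-methylbut-2-ene | CC=C(C)C | starting material
14 | prenyl carbinol (5S,6S,2'S) | C=C([C@@H]([C@H](O[Si](C)(C)C(C)(C)C)CO[Si](C)(C)C(C)(C)C)C(=O)N1[C@@H](Cc2ccccc2)COC1=O)[C@H](CC=C(C)C)O | intermediate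
15 | angelic acid, (Z)-2-methylbut-2-enoic acid | OC(=O)/C(C)=C\C | starting material
16 | angelate imide (5S,6S,2'S) | C=C([C@@H]([C@H](O[Si](C)(C)C(C)(C)C)CO[Si](C)(C)C(C)(C)C)C(=O)N1[C@@H](Cc2ccccc2)COC1=O)[C@H](CC=C(C)C)OC(=O)/C(C)=C\C | intermediate
17 | C4 primary alcohol (5R,6S,2'S) | C=C([C@@H]([C@H](O[Si](C)(C)C(C)(C)C)CO[Si](C)(C)C(C)(C)C)CO)[C@H](CC=C(C)C)OC(=O)/C(C)=C\C | intermediate
18 | C4 aldehyde (5S,6S,2'S) | C=C([C@@H]([C@H](O[Si](C)(C)C(C)(C)C)CO[Si](C)(C)C(C)(C)C)C=O)[C@H](CC=C(C)C)OC(=O)/C(C)=C\C | intermediate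
19 | chloroacetone | CC(=O)CCl | starting material
20 | anti-chlorohydrin (3R,4R,5R,6S,2'S) | C=C([C@@H]([C@H](O[Si](C)(C)C(C)(C)C)CO[Si](C)(C)C(C)(C)C)[C@@H](O)[C@@H](Cl)C(C)=O)[C@H](CC=C(C)C)OC(=O)/C(C)=C\C | intermediate
21 | C4 TBS ether of 20 (3R,4R,5S,6S,2'S) | C=C([C@@H]([C@H](O[Si](C)(C)C(C)(C)C)CO[Si](C)(C)C(C)(C)C)[C@@H](O[Si](C)(C)C(C)(C)C)[C@@H](Cl)C(C)=O)[C@H](CC=C(C)C)OC(=O)/C(C)=C\C | intermediate
22 | C1 primary alcohol (3R,4R,5S,6S,2'S) | C=C([C@@H]([C@H](O[Si](C)(C)C(C)(C)C)CO)[C@@H](O[Si](C)(C)C(C)(C)C)[C@@H](Cl)C(C)=O)[C@H](CC=C(C)C)OC(=O)/C(C)=C\C | intermediate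
23 | keto aldehyde (3R,4R,5S,6S,2'S) | C=C([C@@H]([C@H](O[Si](C)(C)C(C)(C)C)C=O)[C@@H](O[Si](C)(C)C(C)(C)C)[C@@H](Cl)C(C)=O)[C@H](CC=C(C)C)OC(=O)/C(C)=C\C | intermediate
24 | Breslow intermediate of 23, C1 enaminol of the triazolylidene (not isolated) | C=C([C@@H]([C@H](O[Si](C)(C)C(C)(C)C)C(O)=C1N(c2c(F)c(F)c(F)c(F)c2F)N=C2CCCN12)[C@@H](O[Si](C)(C)C(C)(C)C)[C@@H](Cl)C(C)=O)[C@H](CC=C(C)C)OC(=O)/C(C)=C\C | intermediate
25 | chlorohydrin ketol (2R,3R,4R,5S,6S,2'S), 3-chloro-2-hydroxy-2-methylcyclohexanone core (not isolated) | C=C([C@@H]1[C@@H](O[Si](C)(C)C(C)(C)C)[C@@H](Cl)[C@](C)(O)C(=O)[C@H]1O[Si](C)(C)C(C)(C)C)[C@H](CC=C(C)C)OC(=O)/C(C)=C\C | intermediate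
26 | bis-TBS epoxy ketone (2S,3S,4R,5R,6S,2'S) | C=C([C@@H]1[C@@H](O[Si](C)(C)C(C)(C)C)[C@@H]2O[C@]2(C)C(=O)[C@H]1O[Si](C)(C)C(C)(C)C)[C@H](CC=C(C)C)OC(=O)/C(C)=C\C | intermediate
27 | epoxy ketone diol (2S,3S,4R,5R,6S,2'S) | C=C([C@@H]1[C@@H](O)[C@@H]2O[C@]2(C)C(=O)[C@H]1O)[C@H](CC=C(C)C)OC(=O)/C(C)=C\C | intermediate
28 | acetic anhydride | CC(=O)OC(C)=O | starting material
29 | CNP0298051.3 (2S,3S,4R,5R,6S,2'S) | C=C([C@@H]1[C@@H](OC(C)=O)[C@@H]2O[C@]2(C)C(=O)[C@H]1OC(C)=O)[C@H](CC=C(C)C)OC(=O)/C(C)=C\C | target

**Totals and risks**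

Total step count: 17. Longest linear sequence: 17 steps (1 and 2 to 29).

Steps most likely to fail:

1. Step 15 (proposed method). The carbene may be alkylated by the α-chloro ketone, the Breslow intermediate may acylate C3 by SN2 to give a five-membered ketone, or base may trigger Darzens-type closure before the benzoin. Fallback, known chemistry only: starting from 23, radical dechlorination (Bu3SnH, Et3B, air, toluene, 0 °C) should give the chlorine-free keto aldehyde F1. The carbene-catalysed crossed aldehyde–ketone benzoin (same triazolium salt, i-Pr2NEt, CH2Cl2) should close it to α-ketol F2, whose C2 configuration does not matter. Dehydration with Burgess reagent (toluene, 50 °C) should give the 2-methylcyclohexenone F3. Nucleophilic Weitz–Scheffer epoxidation (t-BuOOH, DBU, CH2Cl2), expected anti to the C4 silyloxy group, returns to the route at 26.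

2. Step 11. The amine catalyst may form a dienamine from the α-branched β,γ-unsaturated aldehyde, which would move the C1' double bond into conjugation or eliminate the C6 silyloxy group; facial selectivity may also be poor if catalyst and substrate preferences are mismatched. Fallback: starting from 18, Wittig olefination with 1-(triphenylphosphoranylidene)propan-2-one (toluene, 40 °C) should give E-enone F4. Amine-salt-catalysed asymmetric nucleophilic epoxidation (9-amino-9-deoxy-epi-cinchona alkaloid trifluoroacetate, H2O2, dioxane; the pseudoenantiomer that gives the (3S,4R)-oxirane) should give trans-epoxy ketone F5. Opening with LiCl and AcOH in THF at the carbon α to the ketone, with inversion, returns to the route at 20.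

3. Step 4. The ene step may occur at the C5 methine instead of the methyl group, or the product may be over-oxidised. Fallback: starting from 7, ene-type allylic chlorination with HOCl generated from Ca(OCl)2 and CO2 (CH2Cl2/H2O, 0 °C) should give allylic chloride F6. Oxidation with N-methylmorpholine N-oxide (MeCN, 23 °C) then gives the enal directly and returns to the route at 9, bypassing 8.

**Further compounds**

F1 | step 15 | chlorine-free keto aldehyde (4S,5R,6S,2'S) | C=C([C@@H]([C@H](O[Si](C)(C)C(C)(C)C)C=O)[C@@H](O[Si](C)(C)C(C)(C)C)CC(C)=O)[C@H](CC=C(C)C)OC(=O)/C(C)=C\C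
F2 | step 15 | α-ketol (4S,5R,6S,2'S), C2 epimers | C=C([C@@H]1[C@@H](O[Si](C)(C)C(C)(C)C)CC(C)(O)C(=O)[C@H]1O[Si](C)(C)C(C)(C)C)[C@H](CC=C(C)C)OC(=O)/C(C)=C\C
F3 | step 15 | 2-methylcyclohexenone (4S,5R,6S,2'S) | C=C([C@@H]1[C@@H](O[Si](C)(C)C(C)(C)C)C=C(C)C(=O)[C@H]1O[Si](C)(C)C(C)(C)C)[C@H](CC=C(C)C)OC(=O)/C(C)=C\C
F4 | step 11 | E-enone (5S,6S,2'S) | C=C([C@@H]([C@H](O[Si](C)(C)C(C)(C)C)CO[Si](C)(C)C(C)(C)C)/C=C/C(C)=O)[C@H](CC=C(C)C)OC(=O)/C(C)=C\C
F5 | step 11 | trans-epoxy ketone (3S,4R,5R,6S,2'S) | C=C([C@@H]([C@H](O[Si](C)(C)C(C)(C)C)CO[Si](C)(C)C(C)(C)C)[C@H]1O[C@@H]1C(C)=O)[C@H](CC=C(C)C)OC(=O)/C(C)=C\C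
F6 | step 4 | allylic chloride (5S,6S) | C=C(CCl)[C@@H]([C@H](O[Si](C)(C)C(C)(C)C)CO[Si](C)(C)C(C)(C)C)C(=O)N1[C@@H](Cc2ccccc2)COC1=O
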